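**Retrosynthetic overview**
1. Target 18 ⇐ open chalcone 17. The last step is a catalyst-controlled 6-endo oxa-Michael ring closure (the chalcone isomerase reaction); it forms ring C of the flavanone half and the only stereocentre.
2. 17 ⇐ 16 ⇐ bichalcone 13. Ring C of the flavone half is closed from an α-aryloxy-2'-hydroxychalcone and dehydrogenated (chalcone → flavanone → flavone); the C3–O–aryl ether is already in the chalcone, so two finished flavonoids are never coupled.
3. 13 ⇐ 11 + 12, 11 ⇐ 4 + 10, 4 ⇐ 2 + 3. Two Claisen–Schmidt condensations and one Williamson etherification build the ether-linked bichalcone.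
4. Protecting groups decide which chalcone closes when: MOM (acid-labile) on ring A of the flavone half, benzyl (acid-stable) on ring A of the flavanone half.
5. Ring order: flavone ring C (step 7), then flavanone ring C (step 9). All benzene rings are bought.

Assumption: the quinidine-derived thiourea is taken to give the (2S) closure; the sense is checked on the first run by chiral HPLC and CD, and if it is (2R) the pseudoenantiomeric quinine-derived thiourea is used with nothing else changed.

**Route**

Step 1
Reactants: 1 methyl ketone 1-(2,6-dihydroxy-4-methoxyphenyl)ethanone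
Product: 2 bis-benzyl ketone 1-[2,6-bis(benzyloxy)-4-methoxyphenyl]ethanone
Conditions: BnBr (2.4 equiv), K2CO3, DMF, 80 °C
Reagents that add atoms: benzyl bromide, BrCc1ccccc1
Why: Williamson O-benzylation (SN2) of both phenols, the hydrogen-bonded one needing heat, gives a ketone with no free ortho-hydroxyl, so the chalcone made from it stays open until step 9.

Step 2
Reactants: 2 bis-benzyl ketone; 3 4-hydroxybenzaldehyde
Product: 4 phenolic chalcone (E)-1-[2,6-bis(benzyloxy)-4-methoxyphenyl]-3-(4-hydroxyphenyl)prop-2-en-1-one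
Conditions: KOH (50% aq), EtOH, rt to 50 °C; then 1 M HCl to pH 4
Reagents that add atoms: none
Why: Claisen–Schmidt condensation (aldol addition, then E1cB dehydration) of the methyl ketone enolate with the aldehyde, which tolerates the aldehyde phenoxide at high KOH concentration, gives the thermodynamic E-enone and leaves the phenol free as the handle for step 5.

Step 3
Reactants: 5 phloroglucinol (benzene-1,3,5-triol, anhydrous)
Product: 6 tris-MOM ether 1,3,5-tris(methoxymethoxy)benzene
Conditions: NaH (3.3 equiv), MOMCl (3.3 equiv), DMF, 0 °C to rt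
Reagents that add atoms: chloromethyl methyl ether (MOMCl), COCCl
Why: Threefold Williamson O-alkylation of the sodium phenoxide with the hard electrophile MOMCl gives acetal ethers that are acid-labile protection and also the directing groups for step 4.

Step 4
Reactants: 6 tris-MOM ether; 7 Weinreb amide 2-chloro-N-methoxy-N-methylacetamide
Product: 10 chloroketone 2-chloro-1-[2,4,6-tris(methoxymethoxy)phenyl]ethanone, via aryllithium 8 (not isolated), via tetrahedral lithium adduct 9 (not isolated)
Conditions: n-BuLi, THF, 0 °C; then 7, −78 to −20 °C; then AcOH, −78 °C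
Reagents that add atoms: none
Why: Directed ortho-metalation between two OMOM groups gives the aryllithium, which adds once to the Weinreb amide because the chelated tetrahedral adduct survives until the acid quench (Weinreb ketone synthesis), releasing the α-chloroketone without over-addition.

Step 5
Reactants: 4 phenolic chalcone; 10 chloroketone
Product: 11 aryloxy ketone 2-{4-[(E)-3-[2,6-bis(benzyloxy)-4-methoxyphenyl]-3-oxoprop-1-en-1-yl]phenoxy}-1-[2,4,6-tris(methoxymethoxy)phenyl]ethanone
Conditions: K2CO3, KI (10 mol%), acetone, 55 °C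
Reagents that add atoms: none
Why: Williamson etherification (SN2 at the α-keto carbon, helped by in-situ Finkelstein exchange) installs the future C3–O–aryl bond before any heterocycle exists, and the chloroketone cannot close to a benzofuranone because all three ring-A oxygens are MOM ethers.

Step 6
Reactants: 11 aryloxy ketone; 12 4-(benzyloxy)benzaldehyde
Product: 13 ether-linked bichalcone (Z)-3-[4-(benzyloxy)phenyl]-2-{4-[(E)-3-[2,6-bis(benzyloxy)-4-methoxyphenyl]-3-oxoprop-1-en-1-yl]phenoxy}-1-[2,4,6-tris(methoxymethoxy)phenyl]prop-2-en-1-one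
Conditions: KOH (50% aq), EtOH/THF, 0 °C to rt, 12 in excess (3 equiv)
Reagents that add atoms: none
Why: Claisen–Schmidt condensation of the acidic α-aryloxy methylene with the non-enolisable aldehyde gives the α-aryloxychalcone with the aryl group trans to the carbonyl (either alkene isomer converges in step 7), while the flavanone-side chalcone has no acidic C–H and the excess aldehyde outcompetes Michael addition to it.

Step 7
Reactants: 13 ether-linked bichalcone
Product: 16 flavone–chalcone 2-[4-(benzyloxy)phenyl]-3-{4-[(E)-3-[2,6-bis(benzyloxy)-4-methoxyphenyl]-3-oxoprop-1-en-1-yl]phenoxy}-5,7-dihydroxy-4H-chromen-4-one, via triol chalcone 14 (not isolated), via 3-aryloxyflavanone 15 (not isolated)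
Conditions: HCl (1.25 M in MeOH), THF, 45 °C; evaporate; then I2 (10 mol%), DMSO, 120 °C
Reagents that add atoms: none
Why: Acid removes only the MOM acetals, the freed ortho-hydroxyl closes onto the enone (intramolecular oxa-Michael, chalcone → flavanone), and catalytic iodine in DMSO dehydrogenates the flavanone by α-iodination and HI loss with DMSO as terminal oxidant (the classical oxidative 2'-hydroxychalcone → flavone cyclisation), while the benzyl-blocked second chalcone has no free ortho-hydroxyl and cannot close.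

Step 8
Reactants: 16 flavone–chalcone
Product: 17 open chalcone 3-{4-[(E)-3-(2,6-dihydroxy-4-methoxyphenyl)-3-oxoprop-1-en-1-yl]phenoxy}-5,7-dihydroxy-2-(4-hydroxyphenyl)-4H-chromen-4-one
Conditions: BCl3 (1 M in CH2Cl2, 8 equiv), pentamethylbenzene (9 equiv), CH2Cl2, −78 to −40 °C; MeOH quench at −78 °C, cold water work-up
Reagents that add atoms: none
Why: Lewis-acid debenzylation with BCl3 cleaves the three aryl benzyl ethers at low temperature (the two chelating ortho ethers fastest), pentamethylbenzene traps the benzyl cation by Friedel–Crafts alkylation so the electron-rich rings are not C-benzylated, and the non-chelated methyl ether, the flavone 3-aryl ether and the enone survive.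

Step 9
Reactants: 17 open chalcone
Product: 18 target 5,7-dihydroxy-3-{4-[(2S)-5-hydroxy-7-methoxy-4-oxo-3,4-dihydro-2H-chromen-2-yl]phenoxy}-2-(4-hydroxyphenyl)-4H-chromen-4-one
Conditions: N-[3,5-bis(trifluoromethyl)phenyl]-N'-[(9R)-6'-methoxycinchonan-9-yl]thiourea (20 mol%), 2-MeTHF/toluene 1:1, −20 °C, 48–72 h; cold 0.1 M HCl wash
Reagents that add atoms: none
Why: Proposed new method: a bifunctional cinchona thiourea is asked to act as a small-molecule chalcone isomerase on an unactivated, fully unprotected 2',6'-dihydroxychalcone — the quinuclidine nitrogen takes the proton of the non-chelated 2'-OH, the thiourea N–H pair binds the enone oxygen and the forming enolate, the 6'-OH···O=C hydrogen bond pre-activates the enone and makes the 5-hydroxyflavanone the strongly favoured side of the equilibrium, and the ion-paired phenoxide is delivered to the Si face of C-β to set the 2S centre (intramolecular 6-endo oxa-Michael addition); the closest known reactions are cinchona-thiourea-catalysed asymmetric oxa-Michael closures of 2'-hydroxychalcone-type enones (best with an α-ester activating group) and the enzymatic chalcone isomerase reaction, and the extension lies in the missing activating group and the acidic flavone phenols, tolerable in principle because the only counter-cation any phenoxide can have is the chiral ammonium ion and no achiral base is present.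

**Compound list**
1 | 1-(2,6-dihydroxy-4-methoxyphenyl)ethanone | CC(=O)c1c(O)cc(OC)cc1O | starting material
2 | 1-[2,6-bis(benzyloxy)-4-methoxyphenyl]ethanone | CC(=O)c1c(OCc2ccccc2)cc(OC)cc1OCc1ccccc1 | intermediate
3 | 4-hydroxybenzaldehyde | O=Cc1ccc(O)cc1 | starting material
4 | (E)-1-[2,6-bis(benzyloxy)-4-methoxyphenyl]-3-(4-hydroxyphenyl)prop-2-en-1-one | COc1cc(OCc2ccccc2)c(C(=O)/C=C/c2ccc(O)cc2)c(OCc2ccccc2)c1 | intermediate
5 | phloroglucinol (benzene-1,3,5-triol) | Oc1cc(O)cc(O)c1 | starting material
6 | 1,3,5-tris(methoxymethoxy)benzene | COCOc1cc(OCOC)cc(OCOC)c1 | intermediate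
7 | 2-chloro-N-methoxy-N-methylacetamide | CON(C)C(=O)CCl | starting material
8 | [2,4,6-tris(methoxymethoxy)phenyl]lithium | [Li]c1c(OCOC)cc(OCOC)cc1OCOC | intermediate (not isolated)
9 | lithium 2-chloro-1-[methoxy(methyl)amino]-1-[2,4,6-tris(methoxymethoxy)phenyl]ethan-1-olate | [Li]OC(CCl)(N(C)OC)c1c(OCOC)cc(OCOC)cc1OCOC | intermediate (not isolated)
10 | 2-chloro-1-[2,4,6-tris(methoxymethoxy)phenyl]ethanone | O=C(CCl)c1c(OCOC)cc(OCOC)cc1OCOC | intermediate
11 | 2-{4-[(E)-3-[2,6-bis(benzyloxy)-4-methoxyphenyl]-3-oxoprop-1-en-1-yl]phenoxy}-1-[2,4,6-tris(methoxymethoxy)phenyl]ethanone | COc1cc(OCc2ccccc2)c(C(=O)/C=C/c2ccc(OCC(=O)c3c(OCOC)cc(OCOC)cc3OCOC)cc2)c(OCc2ccccc2)c1 | intermediate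
12 | 4-(benzyloxy)benzaldehyde | O=Cc1ccc(OCc2ccccc2)cc1 | starting material
13 | (Z)-3-[4-(benzyloxy)phenyl]-2-{4-[(E)-3-[2,6-bis(benzyloxy)-4-methoxyphenyl]-3-oxoprop-1-en-1-yl]phenoxy}-1-[2,4,6-tris(methoxymethoxy)phenyl]prop-2-en-1-one | COc1cc(OCc2ccccc2)c(C(=O)/C=C/c2ccc(O/C(=C\c3ccc(OCc4ccccc4)cc3)C(=O)c3c(OCOC)cc(OCOC)cc3OCOC)cc2)c(OCc2ccccc2)c1 | intermediate
14 | (Z)-3-[4-(benzyloxy)phenyl]-2-{4-[(E)-3-[2,6-bis(benzyloxy)-4-methoxyphenyl]-3-oxoprop-1-en-1-yl]phenoxy}-1-(2,4,6-trihydroxyphenyl)prop-2-en-1-one | COc1cc(OCc2ccccc2)c(C(=O)/C=C/c2ccc(O/C(=C\c3ccc(OCc4ccccc4)cc3)C(=O)c3c(O)cc(O)cc3O)cc2)c(OCc2ccccc2)c1 | intermediate (not isolated)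
15 | 2-[4-(benzyloxy)phenyl]-3-{4-[(E)-3-[2,6-bis(benzyloxy)-4-methoxyphenyl]-3-oxoprop-1-en-1-yl]phenoxy}-5,7-dihydroxychroman-4-one (racemic, mixture of 2,3-stereoisomers) | COc1cc(OCc2ccccc2)c(C(=O)/C=C/c2ccc(OC3C(=O)c4c(O)cc(O)cc4OC3c3ccc(OCc4ccccc4)cc3)cc2)c(OCc2ccccc2)c1 | intermediate (not isolated)
16 | 2-[4-(benzyloxy)phenyl]-3-{4-[(E)-3-[2,6-bis(benzyloxy)-4-methoxyphenyl]-3-oxoprop-1-en-1-yl]phenoxy}-5,7-dihydroxy-4H-chromen-4-one | COc1cc(OCc2ccccc2)c(C(=O)/C=C/c2ccc(Oc3c(-c4ccc(OCc5ccccc5)cc4)oc4cc(O)cc(O)c4c3=O)cc2)c(OCc2ccccc2)c1 | intermediate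
17 | 3-{4-[(E)-3-(2,6-dihydroxy-4-methoxyphenyl)-3-oxoprop-1-en-1-yl]phenoxy}-5,7-dihydroxy-2-(4-hydroxyphenyl)-4H-chromen-4-one | COc1cc(O)c(C(=O)/C=C/c2ccc(Oc3c(-c4ccc(O)cc4)oc4cc(O)cc(O)c4c3=O)cc2)c(O)c1 | intermediate
18 | 5,7-dihydroxy-3-{4-[(2S)-5-hydroxy-7-methoxy-4-oxo-3,4-dihydro-2H-chromen-2-yl]phenoxy}-2-(4-hydroxyphenyl)-4H-chromen-4-one | COc1cc(O)c2c(c1)O[C@H](c1ccc(Oc3c(-c4ccc(O)cc4)oc4cc(O)cc(O)c4c3=O)cc1)CC2=O | target

**Totals**
Total steps: 9. Longest linear sequence: 7 (steps 1, 2, 5, 6, 7, 8, 9; the branch through steps 3 and 4 is equally long).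

**Three steps most likely to fail**

Step 9 (asymmetric ring closure). The acidic flavone phenols may hold the amine catalyst away from the reacting chalcone and an uncatalysed racemic closure may compete, so the ee could be low. Fallback, setting out from 17 and returning at 18: close the ring without stereocontrol (NaOAc, EtOH, 60 °C) to the racemic flavanone F1, separate the enantiomers by preparative chiral HPLC on an amylose tris(3,5-dimethylphenylcarbamate) phase to obtain 18 and its (2R) enantiomer F2, and recycle F2 by base-induced racemisation (Et3N, MeOH, 40 °C, reversible ring opening through the chalcone) back to F1. This replaces asymmetric catalysis by resolution with recycling.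

Step 7 (MOM removal, ring closure, dehydrogenation). The acid may attack the aryl enol ether of 13, and hot iodine/HI may iodinate the free ring A or loosen an ortho benzyl ether, which would let the second chalcone close and be oxidised too. Fallback, setting out from 11 and returning at 16 (13, 14 and 15 are bypassed): C-acylate the lithium enolate of 11 (LiN(SiMe3)2, THF, −78 °C) with 4-(benzyloxy)benzoyl chloride to the 2-aryloxy-1,3-diketone F3, then treat F3 with HCl in MeOH/THF at 60 °C, which strips the MOM groups and cyclodehydrates the hydroxy-diketone (Baker–Venkataraman-type closure) to 16 with no oxidant.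

Step 8 (global debenzylation to the open chalcone). The non-chelated 4'-benzyl ether may lag, and HCl formed on quenching may close part of 17 to racemic flavanone. Any such flavanone must be removed by chromatography before step 9, since it cannot be separated from 18 afterwards. Fallback, setting out from 16 and returning at 18: cleave only the two benzyl ethers ortho to the chalcone carbonyl by chelation (MgBr2·OEt2, toluene/Et2O, 60 °C) to the mono-benzyl chalcone F4, run the ring closure of step 9 on F4 to the (2S)-flavanone mono-benzyl ether F5, and remove the last benzyl group by hydrogenolysis (H2, 10 wt% Pd/C, EtOAc, rt) once the enone is gone.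

**Further compounds**
F1 | step 9 | racemic 5,7-dihydroxy-3-[4-(5-hydroxy-7-methoxy-4-oxo-3,4-dihydro-2H-chromen-2-yl)phenoxy]-2-(4-hydroxyphenyl)-4H-chromen-4-one | COc1cc(O)c2c(c1)OC(c1ccc(Oc3c(-c4ccc(O)cc4)oc4cc(O)cc(O)c4c3=O)cc1)CC2=O
F2 | step 9 | (2R) enantiomer of 18 | COc1cc(O)c2c(c1)O[C@@H](c1ccc(Oc3c(-c4ccc(O)cc4)oc4cc(O)cc(O)c4c3=O)cc1)CC2=O
F3 | step 7 | 1-[4-(benzyloxy)phenyl]-2-{4-[(E)-3-[2,6-bis(benzyloxy)-4-methoxyphenyl]-3-oxoprop-1-en-1-yl]phenoxy}-3-[2,4,6-tris(methoxymethoxy)phenyl]propane-1,3-dione | COc1cc(OCc2ccccc2)c(C(=O)/C=C/c2ccc(OC(C(=O)c3ccc(OCc4ccccc4)cc3)C(=O)c3c(OCOC)cc(OCOC)cc3OCOC)cc2)c(OCc2ccccc2)c1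
F4 | step 8 | 2-[4-(benzyloxy)phenyl]-3-{4-[(E)-3-(2,6-dihydroxy-4-methoxyphenyl)-3-oxoprop-1-en-1-yl]phenoxy}-5,7-dihydroxy-4H-chromen-4-one | COc1cc(O)c(C(=O)/C=C/c2ccc(Oc3c(-c4ccc(OCc5ccccc5)cc4)oc4cc(O)cc(O)c4c3=O)cc2)c(O)c1
F5 | step 8 | 2-[4-(benzyloxy)phenyl]-5,7-dihydroxy-3-{4-[(2S)-5-hydroxy-7-methoxy-4-oxo-3,4-dihydro-2H-chromen-2-yl]phenoxy}-4H-chromen-4-one | COc1cc(O)c2c(c1)O[C@H](c1ccc(Oc3c(-c4ccc(OCc5ccccc5)cc4)oc4cc(O)cc(O)c4c3=O)cc1)CC2=O
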